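**Plan**

- Retrosynthesis: the two C6–Br bonds are cut first, back to two C6–B bonds and then to two C6–H bonds of a bromine-free, N-protected 2,4-bis(indol-3-yl)imidazole.
- Next the two indole C3–imidazole bonds (to C2 and to C4) are cut, giving a 2,4-dibromoimidazole and an indol-3-ylboronate, itself made from indole by C3–H borylation.
- Forward: no ring is built. The bought indole and imidazole rings are joined by a double Suzuki coupling, boron is placed on C6 of both benzenoid rings in one operation and exchanged for bromine, and the nitrogen protecting groups are removed.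
- Enabling feature: on each indole the benzenoid ring (C4 to C7) carries only the C6–Br bond, and C6 is meta to N1 and remote from both N1 and C3. With a bulky silyl group on N1 (covering C2–H and C7–H) and the imidazole on C3 (covering C4–H), C6–H is the bond a hindered iridium boryl catalyst should take, alike on both indoles.
- Stereochemistry: none; the target has no stereocentre. Because bromine arrives last, the palladium and iridium steps run on halogen-free indoles.

Key step: step 5

Remark: the imidazole N–H of the target is tautomeric, so 2,4- and 2,5-disubstituted 1H-imidazole are the same compound; 2,4-dibromo-1H-imidazole, indole and B2pin2 are taken as purchasable. Abbreviations: SEM = 2-(trimethylsilyl)ethoxymethyl, TIPS = triisopropylsilyl, Bpin = 4,4,5,5-tetramethyl-1,3,2-dioxaborolan-2-yl, dtbpy = 4,4'-di-tert-butyl-2,2'-bipyridine, SPhos = 2-dicyclohexylphosphino-2',6'-dimethoxybiphenyl, TBAF = tetrabutylammonium fluoride.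

**Route**

Step 1
Reactants: 1 2,4-dibromo-1H-imidazole
Product: 2 2,4-dibromo-1-SEM-imidazole
Conditions: NaH, THF, 0 °C; then SEMCl, 0 °C to rt
Reagents that add atoms: 2-(trimethylsilyl)ethoxymethyl chloride (SEMCl), C[Si](C)(C)CCOCCl
Why: N-Alkylation of the imidazolide anion (SN2 at the chloromethyl ether) should take the nitrogen remote from the C4 bromine, the less hindered one, to give the 1,2,4-pattern, the minor 2,5-dibromo isomer being removed by chromatography.

Step 2
Reactants: 3 indole
Product: 4 1-(triisopropylsilyl)indole
Conditions: NaH, THF, 0 °C; then TIPSCl, rt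
Reagents that add atoms: triisopropylsilyl chloride (TIPSCl), CC(C)[Si](Cl)(C(C)C)C(C)C
Why: N-Silylation of sodium indolide is a standard protection and places the bulky group that later screens C2–H and C7–H.

Step 3
Reactants: 4 1-(triisopropylsilyl)indole; 5 bis(pinacolato)diboron
Product: 6 3-Bpin-1-(triisopropylsilyl)indole
Conditions: [Ir(cod)OMe]2 (cat.), dtbpy (cat.), B2pin2 (0.55 equiv), hexane, 50 °C
Reagents that add atoms: bis(pinacolato)diboron (compound 5), CC1(C)OB(OC1(C)C)B1OC(C)(C)C(C)(C)O1
Why: Iridium-catalysed C–H borylation (Ishiyama–Miyaura–Hartwig) of N-triisopropylsilylindole is known to go to C3, because the silyl group screens C2–H and C7–H and the pyrrole β-C–H is the most reactive bond left, while the substoichiometric diboron limits a second borylation.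

Step 4
Reactants: 2 2,4-dibromo-1-SEM-imidazole; 6 3-Bpin-1-(triisopropylsilyl)indole (2.5 equiv)
Product: 8 1-SEM-2,4-bis(1-triisopropylsilylindol-3-yl)imidazole, via 4-bromo-1-SEM-2-(1-triisopropylsilylindol-3-yl)imidazole 7 (not isolated)
Conditions: Pd(OAc)2 (cat.), SPhos, K3PO4, 1,4-dioxane/H2O, 90 °C
Reagents that add atoms: none
Why: Suzuki–Miyaura coupling with a zerovalent palladium/SPhos catalyst, first at the more reactive C2–Br bond between the two nitrogens and then at C4–Br, is well known for N-protected bromoimidazoles and N-silyl indol-3-ylboron reagents, and with no halogen on the indoles there is no competing oxidative addition.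

Step 5
Reactants: 8 1-SEM-2,4-bis(1-triisopropylsilylindol-3-yl)imidazole; 5 bis(pinacolato)diboron
Product: 9 1-SEM-2,4-bis(6-Bpin-1-triisopropylsilylindol-3-yl)imidazole
Conditions: [Ir(cod)OMe]2 (cat.), 1,10-phenanthroline, B2pin2 (3 equiv), HBpin (cat.), hexane, 80 °C, sealed tube
Reagents that add atoms: bis(pinacolato)diboron (compound 5), CC1(C)OB(OC1(C)C)B1OC(C)(C)C(C)(C)O1
Why: The trivalent iridium tris(boryl) complex (phen)Ir(Bpin)3, formed from [Ir(cod)OMe]2, 1,10-phenanthroline and the boron reagents, cleaves an arene C–H bond by oxidative addition and forms the C–B bond by reductive elimination, after which 5 regenerates the tris(boryl). The closest known reaction type is the sterically governed Ishiyama–Miyaura–Hartwig C–H borylation, which on N-triisopropylsilyl 3-substituted indoles is known to take place at C6. No ring closes and no stereocentre forms; two C–B bonds are made, one on each benzenoid ring. The step needs C6 over C5 on both indoles and no reaction at indole C2–H or imidazole C5–H. Each triisopropylsilyl group covers C2–H and C7–H, the imidazole at C3 covers the peri C4–H, and C5 lies para to N1 and is the more electron-rich, less reactive of the two open positions, so C6 (meta to N1) should be taken. Imidazole C5–H sits between N1–SEM and the C4 indolyl group, and N3 is flanked by two indolyl groups and should bind the catalyst only weakly.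

Step 6
Reactants: 9 1-SEM-2,4-bis(6-Bpin-1-triisopropylsilylindol-3-yl)imidazole
Product: 10 1-SEM-2,4-bis(6-bromo-1-triisopropylsilylindol-3-yl)imidazole
Conditions: CuBr2 (3 equiv per boronate), MeOH/THF/H2O, 70 °C
Reagents that add atoms: copper dibromide (CuBr2), [Cu+2].[Br-].[Br-]
Why: Copper-mediated bromodeboronation of aryl pinacol boronates with CuBr2 in aqueous methanol, the usual partner of iridium borylation, exchanges each C–B bond for C–Br at the same carbon, so the C6 regiochemistry set in step 5 is carried over unchanged.

Step 7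
Reactants: 10 1-SEM-2,4-bis(6-bromo-1-triisopropylsilylindol-3-yl)imidazole
Product: 12 nortopsentin A [2,4-bis(6-bromo-1H-indol-3-yl)-1H-imidazole], via 1-SEM-2,4-bis(6-bromoindol-3-yl)imidazole 11 (not isolated)
Conditions: TBAF (excess), THF, rt then reflux; aqueous work-up
Reagents that add atoms: none
Why: Fluoride-induced N-desilylation frees both indole nitrogens at room temperature, and on heating fluoride attacks the trimethylsilyl group of the SEM ether and triggers β-elimination with loss of ethene and formaldehyde, a standard removal of SEM from imidazole nitrogen that leaves aryl bromides untouched.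

**Compound list**

1 | 2,4-dibromo-1H-imidazole | Brc1c[nH]c(Br)n1 | starting material
2 | 2,4-dibromo-1-{[2-(trimethylsilyl)ethoxy]methyl}imidazole | C[Si](C)(C)CCOCn1cc(Br)nc1Br | intermediate
3 | indole | c1ccc2[nH]ccc2c1 | starting material
4 | 1-(triisopropylsilyl)indole | CC(C)[Si](C(C)C)(C(C)C)n1ccc2ccccc21 | intermediate
5 | bis(pinacolato)diboron | CC1(C)OB(OC1(C)C)B1OC(C)(C)C(C)(C)O1 | starting material
6 | 3-(4,4,5,5-tetramethyl-1,3,2-dioxaborolan-2-yl)-1-(triisopropylsilyl)indole | CC(C)[Si](C(C)C)(C(C)C)n1cc(B2OC(C)(C)C(C)(C)O2)c2ccccc21 | intermediate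
7 | 4-bromo-1-SEM-2-(1-triisopropylsilylindol-3-yl)imidazole (not isolated) | CC(C)[Si](C(C)C)(C(C)C)n1cc(-c2nc(Br)cn2COCC[Si](C)(C)C)c2ccccc21 | intermediate
8 | 1-SEM-2,4-bis(1-triisopropylsilylindol-3-yl)imidazole | CC(C)[Si](C(C)C)(C(C)C)n1cc(-c2cn(COCC[Si](C)(C)C)c(-c3cn([Si](C(C)C)(C(C)C)C(C)C)c4ccccc34)n2)c2ccccc21 | intermediate
9 | 1-SEM-2,4-bis[6-(pinacolboryl)-1-triisopropylsilylindol-3-yl]imidazole | CC(C)[Si](C(C)C)(C(C)C)n1cc(-c2cn(COCC[Si](C)(C)C)c(-c3cn([Si](C(C)C)(C(C)C)C(C)C)c4cc(B5OC(C)(C)C(C)(C)O5)ccc34)n2)c2ccc(B3OC(C)(C)C(C)(C)O3)cc21 | intermediate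
10 | 1-SEM-2,4-bis(6-bromo-1-triisopropylsilylindol-3-yl)imidazole | CC(C)[Si](C(C)C)(C(C)C)n1cc(-c2cn(COCC[Si](C)(C)C)c(-c3cn([Si](C(C)C)(C(C)C)C(C)C)c4cc(Br)ccc34)n2)c2ccc(Br)cc21 | intermediate
11 | 1-SEM-2,4-bis(6-bromo-1H-indol-3-yl)imidazole (not isolated) | C[Si](C)(C)CCOCn1cc(-c2c[nH]c3cc(Br)ccc23)nc1-c1c[nH]c2cc(Br)ccc12 | intermediate
12 | nortopsentin A, 2,4-bis(6-bromo-1H-indol-3-yl)-1H-imidazole | Brc1ccc2c(-c3c[nH]c(-c4c[nH]c5cc(Br)ccc45)n3)c[nH]c2c1 | target

**Summary**

Total step count: 7. Longest linear sequence: 6 steps (indole 3 through steps 2, 3, 4, 5, 6 and 7 to 12).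

**Steps most likely to fail**

Step 5. The catalyst may not discriminate cleanly between C5–H and C6–H, and any leakage is multiplied over two rings; the azole nitrogen may also slow turnover. Fallback: the bromine is brought in with the indole instead of being installed late. The fallback sets out from 2 and comes back at 10. Purchased 6-bromoindole F1 is N-silylated (NaH, TIPSCl, THF) to 6-bromo-1-(triisopropylsilyl)indole F2. Iridium-catalysed C3 borylation under the conditions of step 3, which tolerates aryl bromides, should give 6-bromo-3-Bpin-1-(triisopropylsilyl)indole F3. Double Suzuki coupling of F3 with 2 (Pd(PPh3)4, K3PO4, 1,4-dioxane/H2O, 80 °C) relies on the azole C–Br bonds undergoing oxidative addition before the electron-rich indole C6–Br bond, and gives 10 directly.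

Step 6. Protodeboronation may compete with bromination in hot aqueous methanol, and the HBr formed may strip silyl groups early, exposing the indole nucleus to oxidative bromination by CuBr2. Fallback: a metal-free ipso-substitution of a tetracoordinate borate replaces the copper chemistry. The fallback sets out from 9 and comes back at 10. Treatment of 9 with KHF2 in MeOH/THF/H2O at rt should give the bis(potassium trifluoroborate) of 1-SEM-2,4-bis(1-triisopropylsilylindol-3-yl)imidazole F4. Tetrabutylammonium tribromide (Bu4NBr3) in THF/H2O at rt should then replace each BF3K group by bromine at the same carbon, the silyl groups shielding indole C2 from the electrophile, to give 10.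

Step 4. The reaction may stall after the first coupling, since C4–Br adds to palladium slowly while the indolylboronate protodeboronates and hot aqueous base erodes the N–Si bonds. Fallback: a base-free, anhydrous Negishi coupling replaces the Suzuki coupling. The fallback sets out from 4 and comes back at 8. Bromination of 4 with NBS (THF, −78 °C to rt) gives 3-bromo-1-(triisopropylsilyl)indole F5. Bromine–lithium exchange (t-BuLi, THF, −78 °C) and transmetalation with ZnCl2 give 1-(triisopropylsilyl)indol-3-ylzinc chloride F6. Coupling of F6 (excess) with 2 using Pd(PPh3)4 in THF at 65 °C should give 8.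

**Further compounds**

F1 | step 5 | 6-bromoindole | Brc1ccc2cc[nH]c2c1
F2 | step 5 | 6-bromo-1-(triisopropylsilyl)indole | CC(C)[Si](C(C)C)(C(C)C)n1ccc2ccc(Br)cc21
F3 | step 5 | 6-bromo-3-(4,4,5,5-tetramethyl-1,3,2-dioxaborolan-2-yl)-1-(triisopropylsilyl)indole | CC(C)[Si](C(C)C)(C(C)C)n1cc(B2OC(C)(C)C(C)(C)O2)c2ccc(Br)cc21
F4 | step 6 | dipotassium bis(trifluoroborate) of 1-SEM-2,4-bis(1-triisopropylsilylindol-3-yl)imidazole, boron at C6 of each indole | CC(C)[Si](C(C)C)(C(C)C)n1cc(-c2cn(COCC[Si](C)(C)C)c(-c3cn([Si](C(C)C)(C(C)C)C(C)C)c4cc([B-](F)(F)F)ccc34)n2)c2ccc([B-](F)(F)F)cc21.[K+].[K+]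
F5 | step 4 | 3-bromo-1-(triisopropylsilyl)indole | CC(C)[Si](C(C)C)(C(C)C)n1cc(Br)c2ccccc21
F6 | step 4 | 1-(triisopropylsilyl)indol-3-ylzinc chloride | CC(C)[Si](C(C)C)(C(C)C)n1cc([Zn]Cl)c2ccccc21
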